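Eremophilane numbering is used. Ring B (C5–C10) is an aldol-condensation retron (C6=C7–C8=O). The keto aldehyde behind it is the endo Diels–Alder adduct of tiglaldehyde: the cis C4/C5 methyl pair mirrors the E-enal, and the cis C5–C6/C10–C9 bonds (cis fusion, C10–H β) mirror the endo transition state. One operation therefore joins two open-chain partners, tiglaldehyde and an E-dienyl γ-keto ester that carries C11 from methyl (R)-3-hydroxy-2-methylpropanoate. It closes ring A by catalytic enantioselective [4+2] cycloaddition and then ring B by C7→C6 condensation, setting C4, C5 and C10. Allylic oxidation at C3, two selective reductions and angeloylation finish the synthesis.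

Key step: step 4

Remark on numbering: ring A = C1–C5, C10; ring B = C5–C10; side chain = C11 (CH), C12 (ester C=O), C13 (CH3); β = the face of the C5 methyl group.

Assumption: the (R)-oxazaborolidinium ion is taken to expose the enal face that leads to (5R), as the formyl C–H···O pre-transition-state model suggests. If the sense proves opposite, the (S)-catalyst is used; both antipodes are commercial.

Step 1
Reactants: 1 methyl (2R)-3-hydroxy-2-methylpropanoate
Product: 2 methyl (2S)-3-iodo-2-methylpropanoate
Conditions: I2, PPh3, imidazole, CH2Cl2, 0 °C → rt
Reagents that add atoms: iodine, II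
Why: Appel-type iodination replaces the primary OH by SN2 at CH2, so the neighbouring stereocentre (future C11) is untouched and only its CIP label changes.

Step 2
Reactants: 3 sorbic acid, (2E,4E)-hexa-2,4-dienoic acid
Product: 4 (3E)-hexa-3,5-dienoic acid
Conditions: LDA (2.2 equiv), THF, −78 → 0 °C; then aq HCl, −78 °C
Reagents that add atoms: none
Why: Deconjugative protonation: the extended dienolate dianion is protonated kinetically at the α-carbon, which moves the diene out of conjugation, and the s-trans dienolate should give the 3E alkene.

Step 3
Reactants: 4 (3E)-hexa-3,5-dienoic acid; 2 methyl (2S)-3-iodo-2-methylpropanoate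
Product: 7 methyl (2R,6E)-2-methyl-4-oxonona-6,8-dienoate, via acid chloride 5 (not isolated), via organozinc iodide 6 (not isolated)
Conditions: 4, (COCl)2, cat. DMF, CH2Cl2, 0 °C, evaporate; 2, activated Zn dust, THF, 35 °C; combine, Pd(PPh3)4 (5 mol %), THF, 0 °C → rt
Reagents that add atoms: none
Why: Negishi-type acylation: the stereocentre of the β-ester alkylzinc iodide does not bear the metal and is therefore stable, and Pd(0) couples the reagent with the acid chloride in a base-free medium that should leave the skipped dienone unconjugated.

Step 4
Reactants: 7 methyl (2R,6E)-2-methyl-4-oxonona-6,8-dienoate; 8 tiglaldehyde, (2E)-2-methylbut-2-enal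
Product: 10 methyl (4S,5R,10S,11R)-8-oxoeremophila-1,6-dien-12-oate (cis-fused), via Diels–Alder adduct 9 (not isolated)
Conditions: 8 (3 equiv), (R)-diphenylprolinol-derived B-(o-tolyl)oxazaborolidine·Tf2NH (20 mol %), CH2Cl2, −78 → −20 °C; then piperidine (0.6 equiv), AcOH (0.4 equiv), 4 Å MS, same flask, rt → 40 °C
Reagents that add atoms: none
Why: The N-protonated oxazaborolidine binds the formyl oxygen of 8 (with a formyl C–H···O contact) and lowers its LUMO, and the s-cis E-diene of 7 adds in a concerted, asynchronous normal-demand [4+2] cycloaddition (catalytic enantioselective Diels–Alder reaction of an α-substituted enal), which closes ring A through the C3–C4 and C5–C10 bonds. Piperidinium acetate then quenches the Lewis acid and drives an intramolecular aldol condensation of keto aldehyde 9 (enamine or enol at C7 onto the C6 formyl or iminium carbon, 6-(enolexo)-exo-trig, then loss of water), which closes ring B as the C6=C7–C8=O enone. C4 and C5 receive their cis methyl groups from the E geometry of 8 by suprafacial addition, C10 is set by the formyl-endo transition state with the E-configured diene terminus, which places C6 and C9 cis and hence gives the cis ring fusion, and the absolute sense comes from the aryl-shielded face of the bound enal; C11 comes in with 7 and takes no part. The "ortho" regiochemistry (C10 next to the formyl-bearing C5) follows from the larger HOMO coefficient at the unsubstituted diene terminus C3, which bonds to the β-carbon C4. In the condensation the aldehyde cannot enolise because C5 is quaternary, and of the two ketone α-carbons only C7 reaches C6 through a six-membered ring (C9 would give a cyclobutane), so a single enone can form. The closest known reaction type is the sequential Diels–Alder/aldol annulation of tiglaldehyde with dienyl ketones that gives cis-fused dimethyl octalones.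

Step 5
Reactants: 10 methyl (4S,5R,10S,11R)-8-oxoeremophila-1,6-dien-12-oate
Product: 11 methyl (4R,5R,10S,11R)-3,8-dioxoeremophila-1,6-dien-12-oate
Conditions: Mn(OAc)3·2H2O (10 mol %), t-BuOOH (5 equiv, decane), 3 Å MS, EtOAc, rt
Reagents that add atoms: tert-butyl hydroperoxide, CC(C)(C)OO
Why: Mn(III)-catalysed allylic C–H oxidation (peroxyl radical chain): C3 is the only allylic CH2 (C10–H is tertiary, flanked by quaternary C5, and cannot end as a ketone), and the C1 end of the allyl radical is screened by C9 on the α face and by the C5 methyl on the β face, so oxygen should enter at C3 and give the 1-en-3-one.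

Step 6
Reactants: 11 methyl (4R,5R,10S,11R)-3,8-dioxoeremophila-1,6-dien-12-oate
Product: 12 methyl (4R,5R,10R,11R)-3,8-dioxoeremophil-6-en-12-oate
Conditions: H2 (1 atm), RhCl(PPh3)3 (10 mol %), benzene, rt
Reagents that add atoms: none
Why: Homogeneous hydrogenation selects the unhindered cis-disubstituted C1=C2 over the trisubstituted C6=C7 next to quaternary C5, as in 1,4-dien-3-one to 4-en-3-one reductions; no stereocentre is made, and the neutral medium leaves C4 and C11 alone.

Step 7
Reactants: 12 methyl (4R,5R,10R,11R)-3,8-dioxoeremophil-6-en-12-oate
Product: 13 methyl (3S,4R,5R,10R,11R)-3-hydroxy-8-oxoeremophil-6-en-12-oate (3β-alcohol)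
Conditions: LiBH(s-Bu)3 (1.05 equiv), THF, −78 °C; then AcOH in THF, −78 °C
Reagents that add atoms: none
Why: Bulky-hydride ketone reduction: equatorial attack from the α face, away from the axial C5 methyl, should give the axial 3β-alcohol cis to the C4 methyl (the 2-methylcyclohexanone to cis-alcohol pattern), and the saturated C3 ketone should react faster than the α-substituted, β-neopentyl C8 enone.

Step 8
Reactants: 13 methyl (3S,4R,5R,10R,11R)-3-hydroxy-8-oxoeremophil-6-en-12-oate; 14 angelic acid, (2Z)-2-methylbut-2-enoic acid
Product: 16 methyl (3S,4R,5R,10R,11R)-3-[(2Z)-2-methylbut-2-enoyloxy]-8-oxoeremophil-6-en-12-oate (target), via mixed anhydride 15 (not isolated)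
Conditions: 14, 2,4,6-trichlorobenzoyl chloride, Et3N, toluene, rt; then 13, 75–80 °C
Reagents that add atoms: none
Why: Yamaguchi-type mixed-anhydride esterification without a nucleophilic catalyst transfers the angeloyl group with its Z geometry to hindered secondary alcohols, with retention at C3, and the weak amine base should not deprotonate C11.

Compound list
1 | methyl (2R)-3-hydroxy-2-methylpropanoate | OC[C@@H](C)C(=O)OC | starting material
2 | methyl (2S)-3-iodo-2-methylpropanoate | IC[C@@H](C)C(=O)OC | intermediate
3 | sorbic acid, (2E,4E)-hexa-2,4-dienoic acid | C/C=C/C=C/C(=O)O | starting material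
4 | (3E)-hexa-3,5-dienoic acid | C=C/C=C/CC(=O)O | intermediate
5 | (3E)-hexa-3,5-dienoyl chloride | C=C/C=C/CC(=O)Cl | intermediate
6 | [(2S)-3-methoxy-2-methyl-3-oxopropyl]zinc iodide | I[Zn]C[C@@H](C)C(=O)OC | intermediate
7 | methyl (2R,6E)-2-methyl-4-oxonona-6,8-dienoate | C=C/C=C/CC(=O)C[C@@H](C)C(=O)OC | intermediate
8 | tiglaldehyde, (2E)-2-methylbut-2-enal | C/C=C(\C)C=O | starting material
9 | methyl (2R)-5-[(1S,5S,6R)-6-formyl-5,6-dimethylcyclohex-2-en-1-yl]-2-methyl-4-oxopentanoate | C1C=C[C@H](CC(=O)C[C@@H](C)C(=O)OC)[C@@](C=O)(C)[C@H]1C | intermediate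
10 | methyl (4S,5R,10S,11R)-8-oxoeremophila-1,6-dien-12-oate = methyl (2R)-2-[(4aR,5S,8aS)-4a,5-dimethyl-2-oxo-1,2,4a,5,6,8a-hexahydronaphthalen-3-yl]propanoate | C1C=C[C@@H]2CC(=O)C([C@@H](C)C(=O)OC)=C[C@]2(C)[C@H]1C | intermediate
11 | methyl (4R,5R,10S,11R)-3,8-dioxoeremophila-1,6-dien-12-oate | O=C1C=C[C@@H]2CC(=O)C([C@@H](C)C(=O)OC)=C[C@]2(C)[C@H]1C | intermediate
12 | methyl (4R,5R,10R,11R)-3,8-dioxoeremophil-6-en-12-oate | O=C1CC[C@@H]2CC(=O)C([C@@H](C)C(=O)OC)=C[C@]2(C)[C@H]1C | intermediate
13 | methyl (3S,4R,5R,10R,11R)-3-hydroxy-8-oxoeremophil-6-en-12-oate | O[C@H]1CC[C@@H]2CC(=O)C([C@@H](C)C(=O)OC)=C[C@]2(C)[C@H]1C | intermediate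
14 | angelic acid, (2Z)-2-methylbut-2-enoic acid | C/C=C(/C)C(=O)O | starting material
15 | (2Z)-2-methylbut-2-enoic 2,4,6-trichlorobenzoic anhydride | C/C=C(/C)C(=O)OC(=O)c1c(Cl)cc(Cl)cc1Cl | intermediate
16 | methyl (3S,4R,5R,10R,11R)-3-[(2Z)-2-methylbut-2-enoyloxy]-8-oxoeremophil-6-en-12-oate | C/C=C(/C)C(=O)O[C@H]1CC[C@@H]2CC(=O)C([C@@H](C)C(=O)OC)=C[C@]2(C)[C@H]1C | target

Total step count: 8. Longest linear sequence: 7 steps (steps 2–8, from sorbic acid).

Steps most likely to fail

**Step 4.**
- What may go wrong: acid-promoted migration of the skipped diene of 7 into conjugation with the ketone before cycloaddition.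
- What may go wrong: slow cycloaddition of the trisubstituted enal, with leakage through the exo or the unshielded-face pathway.
- What may go wrong: lactonisation of the aldol intermediate onto the ester before dehydration.
- The fallback separates the two events and postpones the C7–C8 bond. It sets out from 4, which is condensed with ethanethiol (EDC, CH2Cl2) to S-ethyl (3E)-hexa-3,5-dienethioate F1. Its carbonyl group is less basic and less prone to enolise.
- The same catalytic enantioselective Diels–Alder reaction with 8 gives S-ethyl [(1S,5S,6R)-6-formyl-5,6-dimethylcyclohex-2-en-1-yl]ethanethioate F2.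
- A Fukuyama coupling of F2 with organozinc iodide 6 (PdCl2(PPh3)2, toluene), which tolerates the hindered aldehyde, comes back to the route at 9. Compound 9 is now isolated and is closed to 10 with piperidinium acetate in a separate flask.

**Step 5.**
- What may go wrong: poor site control when oxygen is transferred to the delocalised allyl radical (C1 against C3), or competing hydrogen abstraction at C10 or C11.
- The fallback replaces the radical chain by a pericyclic sequence that cannot transpose the alkene. It sets out from 10: catalytic SeO2 with t-BuOOH (ene reaction, then [2,3]-sigmatropic shift, methylene preferred over methine) gives methyl (4R,5R,10S,11R)-3-hydroxy-8-oxoeremophila-1,6-dien-12-oate F3 as a C3 epimer mixture.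
- A Dess–Martin oxidation of both epimers comes back to the route at 11.

**Step 8.**
- What may go wrong: slow acylation of the axial, flanked alcohol, so that long heating allows Z-to-E isomerisation of the acyl donor, epimerisation at C11, or drift of the C6=C7 bond towards the ester.
- The fallback forms the acyl–oxygen bond from an acylpalladium species instead of an activated acid. It sets out from 13, which is treated with (Z)-2-bromobut-2-ene, CO (1 atm), Pd(PPh3)4 and i-Pr2NEt in toluene at 60 °C. This alkoxycarbonylation of a vinyl halide proceeds with retention of alkene geometry and comes back to the route at 16. It makes no new compound (F0).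

Further compounds
F1 | step 4 | S-ethyl (3E)-hexa-3,5-dienethioate | C=C/C=C/CC(=O)SCC
F2 | step 4 | S-ethyl [(1S,5S,6R)-6-formyl-5,6-dimethylcyclohex-2-en-1-yl]ethanethioate | C1C=C[C@H](CC(=O)SCC)[C@@](C=O)(C)[C@H]1C
F3 | step 5 | methyl (4R,5R,10S,11R)-3-hydroxy-8-oxoeremophila-1,6-dien-12-oate (C3 epimers) | OC1C=C[C@@H]2CC(=O)C([C@@H](C)C(=O)OC)=C[C@]2(C)[C@H]1C
F0 | step 8 | none | none
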